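The rings are numbered C1 (C=O beside the ring junction), C2 (CH3), C3 (OH), C4 (C=O), C5 (CH2CH2Ph) and C6 (junction), with primes for the second ring. The chain C1–C6–C6'–C1' running through both rings is read as a succinic diester. C2–C3–C4–C5 of each ring is read as an ethyl alkenyl ketone. The succinate enters as its bis(silyl ketene acetal), a 1,4-dialkoxy-1,4-disilyloxybutadiene. It adds through C6 and C6' to two molecules of (E)-7-phenylhept-4-en-3-one, and base then closes C2 onto C1 in both halves. One flask should thus deliver four C–C bonds and both carbocycles around a pre-existing, crowded C6–C6' bond. Dehydrogenation and para-oxidation complete the synthesis.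

Key step: step 3

Remarks on the chemistry
- Assumption: the target string carries no stereodescriptor, so the C6–C6' axis (four ortho substituents) is treated as unspecified and is made racemic.
- Compound 9 is drawn as a bis-enol and as one diastereomer. All tautomers and diastereomers are carried on together, because step 4 removes C5, C6, C5' and C6' as stereocentres.
- The conjugate addition uses a catalytic silicon Lewis acid. Stoichiometric TiCl4 couples ketene silyl acetals oxidatively, could turn 6 into diethyl fumarate, and would consume the alkoxide needed later in the same flask.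
- The geometry of 6 is not passed on to the target. DMPU is used so that the isomer drawn (OSiMe3 cis to the C2–C3 bond) is the one to be expected, and any other geometric isomer should react alike.

Step 1
Reactants: 1 3-phenylpropanal; 2 diethyl (2-oxobutyl)phosphonate
Product: 3 (E)-7-phenylhept-4-en-3-one
Conditions: LiCl, iPr2NEt, MeCN, 23 °C
Reagents that add atoms: none
Why: This is a Horner–Wadsworth–Emmons olefination under Masamune–Roush conditions, in which lithium chelation lets a mild amine deprotonate the β-ketophosphonate, so the enolisable aldehyde is spared and the stabilised carbanion should give the E-enone.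

Step 2
Reactants: 4 diethyl succinate
Product: 6 (1Z,3Z)-1,4-diethoxy-1,4-bis(trimethylsilyloxy)buta-1,3-diene, via dilithium dienediolate 5 (not isolated)
Conditions: LiN(iPr)2 (2.3 equiv), THF–DMPU, −78 °C, slow addition of 4; Me3SiCl (2.6 equiv), −78 → 23 °C; pentane, cold aq. NaHCO3 wash, vacuum distillation
Reagents that add atoms: chlorotrimethylsilane, C[Si](C)(C)Cl
Why: Double ester enolisation to the vicinal succinate dianion followed by O-silylation is the standard preparation of ketene silyl acetals, with slow addition to excess amide suppressing Claisen self-condensation and DMPU favouring O- over C-silylation and the Z geometry.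

Step 3
Reactants: 3 (E)-7-phenylhept-4-en-3-one (2.1 equiv); 6 (1Z,3Z)-1,4-diethoxy-1,4-bis(trimethylsilyloxy)buta-1,3-diene
Product: 9 3,3'-dimethyl-6,6'-bis(2-phenylethyl)[1,1'-bi(cyclohexane)]-2,2',4,4'-tetrone (bis-enol tautomer; diastereomer mixture drawn as the meso trans,trans isomer), via bis(silyl enol ether) diester 7 (not isolated), via dipotassium bis(dionate) 8 (not isolated)
Conditions: Me3SiNTf2 (5 mol %), CH2Cl2, −78 °C, slow addition of 3, → −20 °C; CH2Cl2 evaporated from the same flask; KOC(CH3)3 (5 equiv), THF–tBuOH, 0 → 50 °C; dilute aq. HCl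
Reagents that add atoms: none
Why: Proposed new method: Me3SiNTf2 silylates the enone oxygen, ketene acetal carbon C6 attacks the β-carbon C5 and silyl transfer regenerates the catalyst, the remaining and still far more nucleophilic terminus C6' does the same with a second enone to give 7, and KOC(CH3)3 then removes both silyl groups while tBuOH shuttles protons so that the first-formed C4 enolates equilibrate with the C2 enolates, each of which acylates its neighbouring ester C1 with loss of ethoxide. The closest known reactions are the Mukaiyama–Michael addition of ketene silyl acetals to acyclic enones and the alkoxide cyclisation of 5-oxoheptanoates to 2-methylcyclohexane-1,3-diones (the malonate Michael–Claisen route to 5-alkylresorcinols); what is new is the twofold use of a succinate donor, which must place two tertiary carbons side by side. Both rings close in the same mode, a 6-(enolendo)-exo-trig Claisen (Dieckmann-type) attack of C2 on C1 and of C2' on C1'. The stereocentres C5, C6, C5' and C6' are not controlled in the addition, C6 and C6' can epimerise under alkoxide and should drift trans to the C5 and C5' side chains, and all four disappear in step 4. The addition must go 1,4 and not 1,2, without [4+2] cycloaddition or redox loss of the diene, which the soft ketene acetal carbon, the inward-pointing oxygen substituent on each diene terminus (it blocks the s-cis conformer) and the non-oxidising catalyst should secure. Closure must go through C2 and not through a 5-exo attack of C4 on the remote ester C1', an alternative opposed by the crowding of a pentasubstituted cyclopentanone and by the greater stability of the 1,3-dione enolate as the sink under equilibrating conditions, and no longer available once the first ring has turned its ester carbon into part of an enolate.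

Step 4
Reactants: 9 3,3'-dimethyl-6,6'-bis(2-phenylethyl)[1,1'-bi(cyclohexane)]-2,2',4,4'-tetrone
Product: 10 3,3'-dimethyl-6,6'-bis(2-phenylethyl)[1,1'-biphenyl]-2,2',4,4'-tetrol (racemic axis)
Conditions: 10% Pd/C, p-cymene, reflux, argon sweep
Reagents that add atoms: none
Why: Catalytic dehydrogenation of cyclohexane-1,3-diones over Pd/C is an established entry to resorcinols, each ring losing one H2 under the driving force of aromatisation while the argon stream removes H2 to limit hydrogen-transfer deoxygenation.

Step 5
Reactants: 10 3,3'-dimethyl-6,6'-bis(2-phenylethyl)[1,1'-biphenyl]-2,2',4,4'-tetrol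
Product: 11 4,4'-dihydroxy-5,5'-dimethyl-2,2'-bis(2-phenylethyl)[1,1'-bi(cyclohexa-1,4-diene)]-3,3',6,6'-tetrone (target)
Conditions: ON(SO3K)2 (5 equiv), aq. KH2PO4, acetone–H2O, 0 → 23 °C; dilute aq. HCl
Reagents that add atoms: dipotassium nitrosodisulfonate ON(SO3K)2, [K+].[K+].[O]N(S(=O)(=O)[O-])S(=O)(=O)[O-]
Why: In this Teuber oxidation one nitrosodisulfonate radical takes the phenolic hydrogen at O–C1 and a second combines at the para carbon C4, the only free ring position (para to O–C3 lies the blocked C6), so collapse should give the C1/C4 quinone with C3–OH retained, as known for 5-alkyl- and 2,5-dialkylresorcinols.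

Compound list
1 | 3-phenylpropanal | O=CCCc1ccccc1 | starting material
2 | diethyl (2-oxobutyl)phosphonate | CCOP(=O)(CC(=O)CC)OCC | starting material
3 | (E)-7-phenylhept-4-en-3-one | CCC(=O)/C=C/CCc1ccccc1 | intermediate
4 | diethyl succinate | CCOC(=O)CCC(=O)OCC | starting material
5 | dilithium 1,4-diethoxybuta-1,3-diene-1,4-diolate, both O–Li cis to the C2–C3 bond (not isolated) | CCO/C([O-])=C/C=C(/OCC)[O-].[Li+].[Li+] | intermediate
6 | (1Z,3Z)-1,4-diethoxy-1,4-bis(trimethylsilyloxy)buta-1,3-diene | CCO/C(O[Si](C)(C)C)=C/C=C(/OCC)O[Si](C)(C)C | intermediate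
7 | diethyl 2,3-bis[1-phenyl-5-(trimethylsilyloxy)hept-4-en-3-yl]butanedioate, mixture of diastereomers and enol ether geometries (not isolated) | CCOC(=O)C(C(CCc1ccccc1)C=C(CC)O[Si](C)(C)C)C(C(CCc1ccccc1)C=C(CC)O[Si](C)(C)C)C(=O)OCC | intermediate
8 | dipotassium bis-enolate of 9, drawn as the meso trans,trans isomer (not isolated) | CC1=C([O-])C[C@H](CCc2ccccc2)[C@@H]([C@H]2[C@H](CCc3ccccc3)CC([O-])=C(C)C2=O)C1=O.[K+].[K+] | intermediate
9 | 3,3'-dimethyl-6,6'-bis(2-phenylethyl)[1,1'-bi(cyclohexane)]-2,2',4,4'-tetrone, bis-enol form, mixture drawn as the meso trans,trans isomer | CC1=C(O)C[C@H](CCc2ccccc2)[C@@H]([C@H]2[C@H](CCc3ccccc3)CC(O)=C(C)C2=O)C1=O | intermediate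
10 | 3,3'-dimethyl-6,6'-bis(2-phenylethyl)[1,1'-biphenyl]-2,2',4,4'-tetrol, racemic axis | Cc1c(O)cc(CCc2ccccc2)c(-c2c(CCc3ccccc3)cc(O)c(C)c2O)c1O | intermediate
11 | 4,4'-dihydroxy-5,5'-dimethyl-2,2'-bis(2-phenylethyl)[1,1'-bi(cyclohexa-1,4-diene)]-3,3',6,6'-tetrone | CC1=C(O)C(=O)C(CCc2ccccc2)=C(C2=C(CCc3ccccc3)C(=O)C(O)=C(C)C2=O)C1=O | target

Total step count: 5. Longest linear sequence: 4 (steps 1 or 2, then 3, 4, 5).

Steps most likely to fail

Step 3.
- The second conjugate addition may stall, because it must join two tertiary carbons next to each other.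
- The ketene acetal may be lost by protodesilylation or by electron transfer to the activated enone.
- Under alkoxide the crowded adduct may fragment by retro-Michael reaction, or close through C4 onto the remote ester.

The fallback uses known chemistry and forms the C6–C6' bond last. It sets out from 3 and comes back at 9. Michael–Claisen annulation of 3 with diethyl malonate (NaOEt, EtOH, reflux) should give ethyl 3-methyl-2,4-dioxo-6-(2-phenylethyl)cyclohexane-1-carboxylate F1. Saponification (aq. NaOH) and acidic decarboxylation should give 2-methyl-5-(2-phenylethyl)cyclohexane-1,3-dione F2, in which C4 and C6 are equivalent. EtOH and TsOH with azeotropic removal of water should give the vinylogous ester 3-ethoxy-2-methyl-5-(2-phenylethyl)cyclohex-2-en-1-one F3. Kinetic α'-deprotonation (LiN(iPr)2, THF, −78 °C) and oxidative enolate homocoupling with CuCl2 in DMF should give 4,4'-diethoxy-3,3'-dimethyl-6,6'-bis(2-phenylethyl)[1,1'-bi(cyclohex-3-ene)]-2,2'-dione F4, each new bond forming anti to the C5 side chain. Aqueous HCl in THF then hydrolyses both enol ethers to 9.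

Step 4.
- Hydrogen released on the catalyst may be transferred back and cause reductive loss of oxygen.
- The second ring may dehydrogenate only sluggishly.
- Long heating may degrade the material.

The fallback sets out from 9 and comes back at 10. It replaces catalytic dehydrogenation by halogen-mediated aromatisation. I2 in refluxing MeOH (enol etherification, α-iodination at C4, loss of HI) should give O-methylated biaryls, drawn as the fully methylated 2,2',4,4'-tetramethoxy-3,3'-dimethyl-6,6'-bis(2-phenylethyl)-1,1'-biphenyl F5. BBr3 (CH2Cl2, −78 → 23 °C) should convert this and any partly methylated material into 10.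

Step 5.
- Radical attack at C4, wedged between C3–OH and the phenethyl chain, may be slow.
- The lipophilic substrate may dissolve poorly in the aqueous medium.
- Over-oxidation or intermolecular phenol coupling may compete.

The fallback sets out from 10 and comes back at 11. It installs the C4 oxygen by ionic chemistry. Vilsmeier–Haack formylation (POCl3, DMF) at the only free positions should give 4,4',6,6'-tetrahydroxy-5,5'-dimethyl-2,2'-bis(2-phenylethyl)[1,1'-biphenyl]-3,3'-dicarbaldehyde F6. Dakin oxidation (H2O2, B(OH)3, cat. H2SO4, THF) should give 3,3'-dimethyl-6,6'-bis(2-phenylethyl)[1,1'-biphenyl]-2,2',4,4',5,5'-hexol F7. Mild oxidation of the two hydroxyhydroquinone rings (FeCl3, aq. EtOH, or air) should then give 11.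

Further compounds
F1 | step 3 | ethyl 3-methyl-2,4-dioxo-6-(2-phenylethyl)cyclohexane-1-carboxylate (diastereomer mixture) | CCOC(=O)C1C(CCc2ccccc2)CC(=O)C(C)C1=O
F2 | step 3 | 2-methyl-5-(2-phenylethyl)cyclohexane-1,3-dione | CC1C(=O)CC(CCc2ccccc2)CC1=O
F3 | step 3 | 3-ethoxy-2-methyl-5-(2-phenylethyl)cyclohex-2-en-1-one (racemic) | CCOC1=C(C)C(=O)CC(CCc2ccccc2)C1
F4 | step 3 | 4,4'-diethoxy-3,3'-dimethyl-6,6'-bis(2-phenylethyl)[1,1'-bi(cyclohex-3-ene)]-2,2'-dione (mixture drawn as the meso trans,trans isomer) | CC1=C(OCC)C[C@H](CCc2ccccc2)[C@@H]([C@H]2[C@H](CCc3ccccc3)CC(OCC)=C(C)C2=O)C1=O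
F5 | step 4 | 2,2',4,4'-tetramethoxy-3,3'-dimethyl-6,6'-bis(2-phenylethyl)-1,1'-biphenyl | COc1cc(CCc2ccccc2)c(-c2c(CCc3ccccc3)cc(OC)c(C)c2OC)c(OC)c1C
F6 | step 5 | 4,4',6,6'-tetrahydroxy-5,5'-dimethyl-2,2'-bis(2-phenylethyl)[1,1'-biphenyl]-3,3'-dicarbaldehyde | Cc1c(O)c(C=O)c(CCc2ccccc2)c(-c2c(CCc3ccccc3)c(C=O)c(O)c(C)c2O)c1O
F7 | step 5 | 3,3'-dimethyl-6,6'-bis(2-phenylethyl)[1,1'-biphenyl]-2,2',4,4',5,5'-hexol | Cc1c(O)c(O)c(CCc2ccccc2)c(-c2c(CCc3ccccc3)c(O)c(O)c(C)c2O)c1O
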